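**Retrosynthetic overview**
1. The seven-membered ring is made last. The benzotropolone is opened to epicatechin gallate 12 (its catechol carbons C5'/C6' become the benzo ring) and the non-natural 2',3',4'-trihydroxy epi-flavan-3-ol 11 (five carbons of its ring B become the tropolone; C4' leaves as CO2). Because 11 is a 4-substituted pyrogallol, the flavan ends up on the tropolone carbon next to the hydroxyl, as drawn.
2. 11 comes from pentabenzyl ether 10. C2 and C3 of 10 are set together (cis, 2R,3R) by a reductive dynamic kinetic resolution of racemic flavan-3-one 9.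
3. 9 comes from flav-3-ene 7 by epoxidation and 1,2-hydride shift. Ring C of 7 is closed from chalcone 4 by carbonyl reduction, ortho-quinone methide formation and oxa-6π electrocyclisation.
4. Chalcone 4 is the aldol condensation product of acetophenone 3 and aldehyde 2 (from 1).
5. Ring order: ring C of the new flavan (step 3), then the tropolone ring (step 7). All rings and both stereocentres of 12 are bought.

Assumption: the target is taken exactly as drawn (free-hydroxyl flavan on the tropolone carbon adjacent to the tropolone hydroxyl, both flavan units 2R,3R-cis), and 3 and 12 are catalogue compounds.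

**Step 1**
Reactants: 1 2,3,4-trihydroxybenzaldehyde
Product: 2 2,3,4-tris(benzyloxy)benzaldehyde
Conditions: BnBr (3.6 equiv), K2CO3 (4.5 equiv), DMF, 60 °C, 12 h
Reagents that add atoms: benzyl bromide BrCc1ccccc1
Why: Williamson ether synthesis on all three phenols (the hydrogen-bonded 2-OH needs the excess reagent and heat) gives a pyrogallol protection that is removed later by hydrogenolysis.

**Step 2**
Reactants: 2 2,3,4-tris(benzyloxy)benzaldehyde; 3 1-[2,4-bis(benzyloxy)-6-hydroxyphenyl]ethanone
Product: 4 (E)-1-[2,4-bis(benzyloxy)-6-hydroxyphenyl]-3-[2,3,4-tris(benzyloxy)phenyl]prop-2-en-1-one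
Conditions: KOH (50% aq, 10 equiv), EtOH/THF 2:1, rt, 36 h
Reagents that add atoms: none
Why: Claisen–Schmidt aldol condensation of the methyl ketone with the non-enolisable aldehyde gives the thermodynamic E-2'-hydroxychalcone, the open-chain C6–C3–C6 precursor from which ring C is closed.

**Step 3**
Reactants: 4 (E)-1-[2,4-bis(benzyloxy)-6-hydroxyphenyl]-3-[2,3,4-tris(benzyloxy)phenyl]prop-2-en-1-one
Product: 7 racemic 5,7-bis(benzyloxy)-2-[2,3,4-tris(benzyloxy)phenyl]-2H-chromene, via allylic alcohol 5 (not isolated), via ortho-quinone methide 6 (not isolated)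
Conditions: NaBH4 (4 equiv), THF/EtOH 1:1, 0 °C to rt; then AcOH, 60 °C
Reagents that add atoms: none
Why: 1,2-reduction of the chalcone carbonyl gives 5, which on acidification loses water to 6 and closes ring C by oxa-6π electrocyclisation (Clark-Lewis flav-3-ene synthesis); C2 is formed racemic, which is harmless because step 5 sets it.

**Step 4**
Reactants: 7 racemic 5,7-bis(benzyloxy)-2-[2,3,4-tris(benzyloxy)phenyl]-2H-chromene
Product: 9 racemic 5,7-bis(benzyloxy)-2-[2,3,4-tris(benzyloxy)phenyl]chroman-3-one, via 3,4-epoxyflavan 8 (not isolated)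
Conditions: dimethyldioxirane (1.05 equiv, acetone), CH2Cl2, −40 °C, Ar; cold evaporation; then InCl3 (5 mol %), THF, 0 °C to rt
Reagents that add atoms: dimethyldioxirane CC1(C)OO1
Why: epoxidation of the electron-rich C3=C4 bond followed by Lewis-acid opening at C4 (cation stabilised by the 5,7-dialkoxy ring A) and 1,2-hydride shift from C3 gives the 3-ketone (Meinwald rearrangement), placing the oxygen at C3 and leaving C2 epimerisable.

**Step 5**
Reactants: 9 racemic 5,7-bis(benzyloxy)-2-[2,3,4-tris(benzyloxy)phenyl]chroman-3-one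
Product: 10 (2R,3R)-5,7-bis(benzyloxy)-2-[2,3,4-tris(benzyloxy)phenyl]chroman-3-ol
Conditions: RuCl(p-cymene)[(R,R)-TsDPEN] (2 mol %; TsDPEN = N-tosyl-1,2-diphenylethane-1,2-diamine), HCO2H/Et3N 5:2, CH2Cl2, 30 °C, 24 h, Ar; recrystallise
Reagents that add atoms: none
Why: Proposed new method: asymmetric transfer hydrogenation with dynamic kinetic resolution of a flavan-3-one, in which C2 (benzylic, alpha to both O1 and the carbonyl) racemises rapidly through the enol under the amine buffer while the chiral ruthenium hydride reduces only one ketone enantiomer and delivers hydride anti to the C2 aryl group, so that both stereocentres are set at once as 2,3-cis (2R,3R); the closest known reactions are Noyori transfer-hydrogenation resolutions of 1-aryl-2-tetralones and isoflavanones to cis alcohols, and the catalyst hand is checked on the first run because the mirror-image complex gives ent-10.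

**Step 6**
Reactants: 10 (2R,3R)-5,7-bis(benzyloxy)-2-[2,3,4-tris(benzyloxy)phenyl]chroman-3-ol
Product: 11 (2R,3R)-2-(2,3,4-trihydroxyphenyl)chromane-3,5,7-triol
Conditions: H2 (1 atm), Pd(OH)2/C (20 wt %), degassed THF/MeOH 1:1, rt, 6 h; filter under Ar, use at once
Reagents that add atoms: none
Why: neutral hydrogenolysis removes the five benzyl ethers without touching C2 or C3 (as in the final step of benzyl-protected catechin syntheses), giving the air-sensitive free pyrogallol flavan.

**Step 7**
Reactants: 11 (2R,3R)-2-(2,3,4-trihydroxyphenyl)chromane-3,5,7-triol; 12 (−)-epicatechin 3-O-gallate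
Product: 16 (2R,3R)-5,7-dihydroxy-2-{3,4,6-trihydroxy-5-oxo-7-[(2R,3R)-3,5,7-trihydroxychroman-2-yl]-5H-benzo[7]annulen-1-yl}chroman-3-yl 3,4,5-trihydroxybenzoate, via ECG ortho-quinone 13 (not isolated), via biaryl Michael adduct 14 (not isolated), via bicyclo[3.2.1]octane adduct 15 (not isolated)
Conditions: mushroom tyrosinase (dicopper oxidase of Agaricus bisporus, catalytic), air, citrate–phosphate buffer pH 5.5/acetone 9:1, 25 °C; 11 added over 2 h to 12 (2 equiv); EtOAc extraction, Sephadex LH-20, C18 HPLC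
Reagents that add atoms: none
Why: the enzyme is expected to oxidise the catechol ring of 12 in preference to pyrogallol-type rings; the quinone 13 is attacked at C6' by the most nucleophilic carbon of 11 (C5', ortho and para to hydroxyls) to give 14, and further oxidation, carbonyl addition across the ring (15) and oxidative loss of C4' as CO2 close the benzotropolone (purpurogallin/theaflavin-type oxidative annulation) with the flavan next to the tropolone hydroxyl and all four stereocentres untouched.

**Compound list**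
1 | 2,3,4-trihydroxybenzaldehyde | O=Cc1ccc(O)c(O)c1O | starting material
2 | 2,3,4-tris(benzyloxy)benzaldehyde | O=Cc1ccc(OCc2ccccc2)c(OCc2ccccc2)c1OCc1ccccc1 | intermediate
3 | 1-[2,4-bis(benzyloxy)-6-hydroxyphenyl]ethanone | CC(=O)c1c(O)cc(OCc2ccccc2)cc1OCc1ccccc1 | starting material
4 | (E)-1-[2,4-bis(benzyloxy)-6-hydroxyphenyl]-3-[2,3,4-tris(benzyloxy)phenyl]prop-2-en-1-one | O=C(/C=C/c1ccc(OCc2ccccc2)c(OCc2ccccc2)c1OCc1ccccc1)c1c(O)cc(OCc2ccccc2)cc1OCc1ccccc1 | intermediate
5 | allylic alcohol: (E)-1-[2,4-bis(benzyloxy)-6-hydroxyphenyl]-3-[2,3,4-tris(benzyloxy)phenyl]prop-2-en-1-ol (racemic, not isolated) | OC(/C=C/c1ccc(OCc2ccccc2)c(OCc2ccccc2)c1OCc1ccccc1)c1c(O)cc(OCc2ccccc2)cc1OCc1ccccc1 | intermediate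
6 | ortho-quinone methide: 3,5-bis(benzyloxy)-6-{(E)-3-[2,3,4-tris(benzyloxy)phenyl]allylidene}cyclohexa-2,4-dien-1-one (not isolated) | O=C1C=C(OCc2ccccc2)C=C(OCc2ccccc2)C1=C/C=C/c1ccc(OCc2ccccc2)c(OCc2ccccc2)c1OCc1ccccc1 | intermediate
7 | 5,7-bis(benzyloxy)-2-[2,3,4-tris(benzyloxy)phenyl]-2H-chromene (racemic at C2) | C1=Cc2c(OCc3ccccc3)cc(OCc3ccccc3)cc2OC1c1ccc(OCc2ccccc2)c(OCc2ccccc2)c1OCc1ccccc1 | intermediate
8 | 3,4-epoxyflavan: 5,7-bis(benzyloxy)-3,4-epoxy-2-[2,3,4-tris(benzyloxy)phenyl]chromane (racemic, mainly anti to the aryl group, not isolated; its stereochemistry is erased in the same step) | O1C2C1c1c(OCc3ccccc3)cc(OCc3ccccc3)cc1OC2c1ccc(OCc2ccccc2)c(OCc2ccccc2)c1OCc1ccccc1 | intermediate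
9 | 5,7-bis(benzyloxy)-2-[2,3,4-tris(benzyloxy)phenyl]chroman-3-one (racemic, C2 labile) | O=C1Cc2c(OCc3ccccc3)cc(OCc3ccccc3)cc2OC1c1ccc(OCc2ccccc2)c(OCc2ccccc2)c1OCc1ccccc1 | intermediate
10 | (2R,3R)-5,7-bis(benzyloxy)-2-[2,3,4-tris(benzyloxy)phenyl]chroman-3-ol (2,3-cis) | O[C@@H]1Cc2c(OCc3ccccc3)cc(OCc3ccccc3)cc2O[C@@H]1c1ccc(OCc2ccccc2)c(OCc2ccccc2)c1OCc1ccccc1 | intermediate
11 | (2R,3R)-2-(2,3,4-trihydroxyphenyl)chromane-3,5,7-triol (2,3-cis) | Oc1ccc([C@H]2Oc3cc(O)cc(O)c3C[C@H]2O)c(O)c1O | intermediate
12 | (−)-epicatechin 3-O-gallate, (2R,3R)-2-(3,4-dihydroxyphenyl)-5,7-dihydroxychroman-3-yl 3,4,5-trihydroxybenzoate | O=C(O[C@@H]1Cc2c(O)cc(O)cc2O[C@@H]1c1ccc(O)c(O)c1)c1cc(O)c(O)c(O)c1 | starting material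
13 | ECG ortho-quinone: (2R,3R)-2-(3,4-dioxocyclohexa-1,5-dien-1-yl)-5,7-dihydroxychroman-3-yl 3,4,5-trihydroxybenzoate (not isolated) | O=C(O[C@@H]1Cc2c(O)cc(O)cc2O[C@@H]1C1=CC(=O)C(=O)C=C1)c1cc(O)c(O)c(O)c1 | intermediate
14 | biaryl Michael adduct: C6' of the catechol ring of 12 bonded to C5' of ring B of 11, both rings as phenols (not isolated) | O=C(O[C@@H]1Cc2c(O)cc(O)cc2O[C@@H]1c1cc(O)c(O)cc1-c1cc([C@H]2Oc3cc(O)cc(O)c3C[C@H]2O)c(O)c(O)c1O)c1cc(O)c(O)c(O)c1 | intermediate
15 | bicyclo[3.2.1]octane adduct: catechol-fused bridged trione-ol with C4' of 11 as the one-carbon keto bridge; bridgehead configuration not assigned (not isolated) | O=C(O[C@@H]1Cc2c(O)cc(O)cc2O[C@@H]1c1cc(O)c(O)c2c1C1C=C([C@H]3Oc4cc(O)cc(O)c4C[C@H]3O)C(=O)C2(O)C1=O)c1cc(O)c(O)c(O)c1 | intermediate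
16 | CNP0217128.1, (2R,3R)-5,7-dihydroxy-2-{3,4,6-trihydroxy-5-oxo-7-[(2R,3R)-3,5,7-trihydroxychroman-2-yl]-5H-benzo[7]annulen-1-yl}chroman-3-yl 3,4,5-trihydroxybenzoate | O=C(O[C@@H]1Cc2c(O)cc(O)cc2O[C@@H]1c1cc(O)c(O)c2c(=O)c(O)c([C@H]3Oc4cc(O)cc(O)c4C[C@H]3O)ccc12)c1cc(O)c(O)c(O)c1 | target

**Totals**
Total steps: 7. Longest linear sequence: 7 (1 → 2 → 4 → 7 → 9 → 10 → 11 → 16); 3 and 12 enter as bought materials.

**Three steps most likely to fail**

Step 4 (epoxidation and rearrangement). The very stabilised C4 cation may be trapped, may dimerise onto another ring A, or may undergo ring contraction instead of the hydride shift. The fallback sets out from 7: hydroboration with BH3·SMe2 in THF at 0 °C followed by NaOH/H2O2 puts boron at C3 anti to the aryl group and gives the racemic 2,3-trans-flavan-3-ol F1. Oxidation of this alcohol with Dess–Martin periodinane in CH2Cl2 then gives the ketone, so the fallback comes back to the route at 9.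

Step 5 (reductive dynamic kinetic resolution). The ketone is hindered and air-sensitive, and neither the facial selectivity nor the catalyst hand is precedented for this ring system. The fallback sets out from 9 and gives up the catalytic resolution: LiBH(sec-Bu)3 in THF at −78 °C reduces anti to the aryl group to the racemic cis-flavan-3-ol F2. This is esterified with (S)-O-methylmandelic acid (DCC, DMAP, CH2Cl2), and the two diastereomeric esters are separated on silica. The (2R,3R)-flavan-3-yl (S)-2-methoxy-2-phenylacetate F3 is cleaved with K2CO3 in MeOH/THF, and the fallback comes back to the route at 10.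

Step 7 (crossed oxidative annulation). Three things can lower the yield:
- redox exchange between 13 and 11, followed by self-coupling of 11;
- the galloyl ring of 12 reacting as a second pyrogallol;
- epimerisation at C2 of the new flavan through a quinone methide.

The fallback sets out from 12 and 11 and separates the oxidation events. 12 alone is oxidised with NaIO4 (1 equiv, MeCN/H2O, 0 °C) to the ortho-quinone 13. 11 (0.4 equiv) is then added under argon so that no external oxidant is present while the C–C bonds form. A second equivalent of 13 takes the Michael adduct 14 on to the bicyclic adduct 15, which is isolated on Sephadex LH-20. In a separate operation 15 is oxidised with air in NaHCO3 buffer (pH 7.5), losing CO2, and the fallback comes back to the route at 16. It passes only through compounds already in the list (F0: no new compound).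

**Further compounds**
F1 | step 4 | racemic 2,3-trans-5,7-bis(benzyloxy)-2-[2,3,4-tris(benzyloxy)phenyl]chroman-3-ol (2R,3S enantiomer drawn) | O[C@H]1Cc2c(OCc3ccccc3)cc(OCc3ccccc3)cc2O[C@@H]1c1ccc(OCc2ccccc2)c(OCc2ccccc2)c1OCc1ccccc1
F2 | step 5 | racemic 2,3-cis-5,7-bis(benzyloxy)-2-[2,3,4-tris(benzyloxy)phenyl]chroman-3-ol (2R,3R enantiomer drawn) | O[C@@H]1Cc2c(OCc3ccccc3)cc(OCc3ccccc3)cc2O[C@@H]1c1ccc(OCc2ccccc2)c(OCc2ccccc2)c1OCc1ccccc1
F3 | step 5 | (2R,3R)-5,7-bis(benzyloxy)-2-[2,3,4-tris(benzyloxy)phenyl]chroman-3-yl (S)-2-methoxy-2-phenylacetate | CO[C@H](C(=O)O[C@@H]1Cc2c(OCc3ccccc3)cc(OCc3ccccc3)cc2O[C@@H]1c1ccc(OCc2ccccc2)c(OCc2ccccc2)c1OCc1ccccc1)c1ccccc1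
F0 | step 7 | none | none
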